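Ring A of the target is a cyclohexene (C3=C4) fused through C5–C10 to ring B, so the decalin is cut in a retro-[4+2] sense into a C2=C3–C4=C5 diene and a C10=C1 dienophile held together by the C6–C9 chain. One thermal intramolecular Diels–Alder reaction of an (E)-vinyl sulfone then forms C5–C10 and C1–C2, closes both rings and sets C5, C10 and C1; the sulfone is excised afterwards. The precursor is an acyclic 1,3,9-decatriene from D-tartrate: (E)-diene, C6/C7 trans-acetonide, C8 methyl carbinol as its triethylsilyl ether, quaternary C9 carrying the methyl group, a benzyloxymethyl group (C11) and the sulfonylvinyl group.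

Key step: step 16

Remark on numbering: locants C1–C20 are those of the target (ring A = C1–C5 and C10; ring B = C5–C10; C17 on C8, C18 on C4, C19 on C5, C20 on C9; side chain C11–C16).
Remark on C8: the C9 allyl unit must add to the C8 methyl ketone under non-chelation (Felkin–Anh) control, because addition through an O7 chelate would give the C8 epimer; a boron reagent is therefore used.
Remark on protecting groups: O11 is carried as a benzyl ether, since a primary silyl ether could not be removed dependably beside the tertiary O8 silyl ether; O10 is a primary triethylsilyl ether until the dienophile is installed.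

Step 1
Reactants: 1 dimethyl (4S,5S)-2,2-dimethyl-1,3-dioxolane-4,5-dicarboxylate
Product: 2 (4S,5S)-N4,N5-dimethoxy-N4,N5,2,2-tetramethyl-1,3-dioxolane-4,5-dicarboxamide
Conditions: MeNH(OMe)·HCl, i-PrMgCl, THF, −20 to 0 °C
Reagents that add atoms: N,O-dimethylhydroxylamine hydrochloride, CNOC.Cl
Why: Aminolysis of both esters by the magnesium amide (Weinreb amide synthesis) should leave C6 and C7 untouched, their trans arrangement on the dioxolane being also the thermodynamically preferred one.

Step 2
Reactants: 2 bis-Weinreb amide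
Product: 3 (4S,5S)-5-acetyl-N-methoxy-N,2,2-trimethyl-1,3-dioxolane-4-carboxamide (C8 methyl ketone)
Conditions: MeMgBr (1.0 equiv), THF, −78 to 0 °C; aq. NH4Cl
Reagents that add atoms: methylmagnesium bromide, C[Mg]Br
Why: Weinreb ketone synthesis, in which the chelated tetrahedral adduct survives until work-up, so that with one equivalent of Grignard reagent mono-addition to the C2-symmetric diamide should dominate and unreacted 2 can be recycled.

Step 3
Reactants: 4 4-(benzyloxy)but-2-yn-1-ol
Product: 6 (Z)-4-(benzyloxy)-3-iodobut-2-en-1-ol, via cyclic vinylalanate 5 (not isolated)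
Conditions: NaAlH2(OCH2CH2OMe)2, THF, 0 °C; then I2, −78 °C
Reagents that add atoms: iodine, II
Why: Hydroxyl-directed trans-hydroalumination of the propargylic alcohol places aluminium on C3 in a five-membered alanate, and iodinolysis of the C–Al bond with retention should give the (Z)-iodide.

Step 4
Reactants: 6 (Z)-4-(benzyloxy)-3-iodobut-2-en-1-ol
Product: 7 (E)-4-(benzyloxy)-3-methylbut-2-en-1-ol
Conditions: Me2CuLi (excess), Et2O, −30 to 0 °C
Reagents that add atoms: lithium dimethylcuprate, [Li+].C[Cu-]C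
Why: Corey–Posner cuprate substitution of the vinyl iodide proceeds with retention, which fixes the benzyloxymethyl group (later C11) trans to the carbinol carbon (later C1).

Step 5
Reactants: 7 (E)-4-(benzyloxy)-3-methylbut-2-en-1-ol
Product: 8 (E)-[4-(benzyloxy)-3-methylbut-2-en-1-yl]boronic acid (extracted and kept in solution under argon)
Conditions: B2(OH)4, Pd(MeCN)4(BF4)2 (2 mol %), DMSO/MeOH, rt, Ar
Reagents that add atoms: tetrahydroxydiboron, OB(O)B(O)O
Why: Palladium-catalysed allylic borylation (Miyaura type) of the allylic alcohol runs through an η3-allyl complex that accepts boron at the unsubstituted terminus with retention of the alkene geometry.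

Step 6
Reactants: 3 C8 methyl ketone; 8 allylboronic acid
Product: 9 (4S,5S)-5-[(2R,3S)-3-[(benzyloxy)methyl]-2-hydroxy-3-methylpent-4-en-2-yl]-N-methoxy-N,2,2-trimethyl-1,3-dioxolane-4-carboxamide (6S,7S,8R,9S)
Conditions: THF, 3 Å MS, rt, Ar; aq. NaHCO3
Reagents that add atoms: none
Why: Allylboration of the ketone through a Zimmerman–Traxler chair (C17 methyl axial, dioxolanyl group equatorial, C11 equatorial because it is trans to CH2B) should set the C8/C9 relationship, while the non-chelating boron leaves the carbonyl face to Felkin–Anh (Cornforth) control by the C7–O7 bond, giving the 8R carbinol and the quaternary C9 of the target.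

Step 7
Reactants: 9 tertiary homoallylic alcohol
Product: 11 (4S,5S)-5-[(2R,3S)-3-[(benzyloxy)methyl]-2,4-dihydroxy-3-methylbutan-2-yl]-N-methoxy-N,2,2-trimethyl-1,3-dioxolane-4-carboxamide, via hydroxy aldehyde 10 (not isolated)
Conditions: O3, CH2Cl2/MeOH, −78 °C; then NaBH4, −78 to 0 °C
Reagents that add atoms: ozone, [O-][O+]=O
Why: Ozonolysis (Criegee mechanism) of the only alkene with borohydride work-up turns the vinyl group into the C10 hydroxymethyl group, the immediate reduction keeping the β-hydroxy aldehyde from retro-aldol cleavage while Weinreb amide and benzyl ether stay inert.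

Step 8
Reactants: 11 diol
Product: 12 O8,O10-bis(triethylsilyl) ether of 11 (6S,7S,8R,9R)
Conditions: TESOTf, 2,6-lutidine, CH2Cl2, −78 to 0 °C
Reagents that add atoms: triethylsilyl trifluoromethanesulfonate, CC[Si](CC)(CC)OS(=O)(=O)C(F)(F)F
Why: Silylation with the silyl triflate is forceful enough to cap the hindered tertiary O8 together with the primary O10, which blocks retro-aldol pathways in all later carbonyl steps.

Step 9
Reactants: 12 bis-silyl ether; 13 N-methoxy-N-methylpropanamide
Product: 14 β-keto Weinreb amide (C5 ketone, C3 amide, C4 epimers; 6S,7S,8R,9R)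
Conditions: 13, LDA, THF, −78 °C; then 12, −78 to −20 °C; aq. NH4Cl
Reagents that add atoms: none
Why: Claisen-type acylation of the amide enolate by the Weinreb amide stops at the ketone because the β-keto amide is deprotonated at C4 as it forms, which also protects C6 from epimerisation.

Step 10
Reactants: 14 β-keto Weinreb amide
Product: 16 (Z)-enol triflate at C5 (triflyloxy group cis to C3; 6S,7S,8R,9R), via sodium enolate 15 (not isolated)
Conditions: NaH, CH2Cl2, 0 °C; then Tf2O, −78 to −20 °C
Reagents that add atoms: trifluoromethanesulfonic anhydride, O=S(=O)(OS(=O)(=O)C(F)(F)F)C(F)(F)F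
Why: O-Sulfonylation of the sodium-chelated, U-shaped β-keto amide enolate should give the enol triflate with the triflyloxy group cis to the C3 carbonyl group, the geometry needed for C4=C5.

Step 11
Reactants: 16 (Z)-enol triflate
Product: 17 (E)-α,β-unsaturated Weinreb amide with tetrasubstituted C4=C5 (C19 cis to C3; 6R,7S,8R,9R)
Conditions: MeZnCl, Pd(PPh3)4 (5 mol %), THF, 50 °C
Reagents that add atoms: methylzinc chloride, C[Zn]Cl
Why: Negishi coupling of the enol triflate proceeds with retention, so the new C19 methyl group stands cis to C3 and C6 trans to C3.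

Step 12
Reactants: 17 unsaturated Weinreb amide
Product: 18 (E)-enal (C3 aldehyde; 6R,7S,8R,9R)
Conditions: DIBAL-H, THF, −78 °C; Rochelle salt
Reagents that add atoms: none
Why: DIBAL-H reduction of a Weinreb amide stops at the aldehyde through the chelated aluminium hemiaminal, and no other reducible group is present.

Step 13
Reactants: 18 enal
Product: 19 (E)-diene C2=C3–C4=C5 with O8 and O10 triethylsilyl ethers (6R,7S,8R,9R)
Conditions: Ph3PCH3Br, KHMDS, THF, −78 to 0 °C
Reagents that add atoms: methyltriphenylphosphonium bromide, C[P+](c1ccccc1)(c1ccccc1)c1ccccc1.[Br-]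
Why: Wittig methylenation of the enal adds C2 and completes the diene without touching the silyl ethers or the C4=C5 geometry.

Step 14
Reactants: 19 diene bis-silyl ether
Product: 20 C10 aldehyde (diene, O8 triethylsilyl ether, O11 benzyl ether; 6R,7S,8R,9S)
Conditions: (COCl)2, DMSO, CH2Cl2, −78 to −30 °C; then Et3N
Reagents that add atoms: none
Why: Under Swern conditions a primary triethylsilyl ether is cleaved by the chlorosulfonium salt and oxidised in the same flask, whereas the tertiary O8 silyl ether is too hindered to react, so the C10 aldehyde is unveiled beside the diene in one operation.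

Step 15
Reactants: 20 C10 aldehyde; 21 diethyl (phenylsulfonyl)methylphosphonate
Product: 22 sulfonyl triene (C6/C7 acetonide, O8 triethylsilyl, O11 benzyl, (E)-C10=C1 vinyl sulfone; 6R,7S,8R,9S)
Conditions: 21, NaH, THF, 0 °C to rt
Reagents that add atoms: none
Why: Horner–Wadsworth–Emmons olefination of the non-enolisable neopentyl aldehyde with the sulfonyl-stabilised phosphonate gives the (E)-vinyl sulfone.

Step 16
Reactants: 22 sulfonyl triene
Product: 23 C1-phenylsulfonyl trans-octalin (C6/C7 acetonide, O8 triethylsilyl, O11 benzyl; 1R,5R,6R,7S,8R,9S,10S)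
Conditions: PhMe (degassed, 0.005 M), BHT, 180 °C, sealed tube
Reagents that add atoms: none
Why: A concerted, suprafacial thermal [4+2] cycloaddition (type 1 intramolecular Diels–Alder reaction of a 1,3,9-decatriene with a vinyl sulfone dienophile, a known class) joins C5 to C10 and C1 to C2. Ring B closes through the C5–C10 bond as the six-membered ring made by the four-atom tether C6–C9 in a chair-like array, and ring A closes as the new cyclohexene (C1–C2–C3=C4–C5–C10) of the cycloaddition itself. C5 is fixed by the (E)-geometry of C4=C5 (C6 outside, C19 inside) together with the diene face chosen by the C6/C7 trans-dioxolane, which can span ring B only with O6 and O7 equatorial and so allows a single chair; C10 follows from the tether-exo (sulfone-endo) approach that gives the trans ring fusion; C1 follows from the (E)-vinyl sulfone and is erased later. The step needs trans-fusion selectivity and one diene face, and both should be secured by that acetonide-locked chair, in which C19 and H10 end up anti. The sulfone lowers the dienophile LUMO; the fully substituted diene terminus with its inside methyl group and the developing 1,3-diaxial C19/C20 contact make this the slow step that carries the risk, with a [1,5]-hydrogen shift from C19 as the competing path.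

Step 17
Reactants: 23 sulfonyl octalin
Product: 24 C11 primary alcohol, C1 methylene (C6/C7 acetonide, O8 triethylsilyl; 5R,6R,7S,8R,9S,10S)
Conditions: Na, liquid NH3/THF, −78 °C; NH4Cl
Reagents that add atoms: none
Why: Dissolving-metal reduction cleaves the C1–S bond (reductive desulfonylation) and the benzyl ether in one operation, while the isolated C3=C4 alkene, the acetonide and the tertiary silyl ether are inert.

Step 18
Reactants: 24 C11 alcohol
Product: 25 C11 aldehyde (5R,6R,7S,8R,9R,10S)
Conditions: Dess–Martin periodinane, NaHCO3, CH2Cl2, rt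
Reagents that add atoms: none
Why: Dess–Martin oxidation of the neopentyl primary alcohol gives an aldehyde without α-hydrogen, so nothing can epimerise.

Step 19
Reactants: 25 C11 aldehyde
Product: 26 (E)-C11=C12 alkenyl pinacol boronate (5R,6R,7S,8R,9R,10S)
Conditions: CH2(Bpin)2, LiTMP, THF, 0 °C; then 25, −78 °C to rt
Reagents that add atoms: bis(pinacolato)borylmethane, CC1(C)OB(CB2OC(C)(C)C(C)(C)O2)OC1(C)C
Why: Boron–Wittig olefination, in which addition of the lithiated gem-diboronate and syn B–O elimination should give the (E)-alkenylboronate and so create C11=C12.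

Step 20
Reactants: 26 alkenyl boronate; 27 4-bromofuran-2(5H)-one
Product: 28 (E)-dienyl butenolide with C6/C7 acetonide and O8 triethylsilyl ether (5R,6R,7S,8R,9R,10S)
Conditions: PdCl2(dppf) (5 mol %), K3PO4, THF/H2O, 45 °C
Reagents that add atoms: none
Why: Suzuki–Miyaura coupling of the alkenylboronate with the vinylogous acyl bromide forms C12–C13 with retention of the (E)-geometry.

Step 21
Reactants: 28 protected dienyl butenolide
Product: 29 6,7,8-triol (5R,6R,7S,8R,9R,10S)
Conditions: 2 M aq. HCl/MeOH/THF, rt to 40 °C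
Reagents that add atoms: none
Why: Acid-catalysed acetal hydrolysis and silyl ether solvolysis remove both protecting groups, the strained trans-fused dioxolane opening readily under conditions the butenolide and the C3=C4 alkene should tolerate.

Step 22
Reactants: 29 triol
Product: 30 target, 6,7-diacetate (5R,6R,7S,8R,9R,10S)
Conditions: Ac2O, pyridine, DMAP (cat.), CH2Cl2, rt
Reagents that add atoms: acetic anhydride, CC(=O)OC(C)=O
Why: DMAP-catalysed acetylation esterifies the two equatorial secondary hydroxyl groups, while the tertiary C8 hydroxyl next to the quaternary C9 is too hindered to react.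

Compound list

1 | dimethyl (4S,5S)-2,2-dimethyl-1,3-dioxolane-4,5-dicarboxylate | COC(=O)[C@H]1OC(C)(C)O[C@@H]1C(=O)OC | starting material
2 | (4S,5S)-N4,N5-dimethoxy-N4,N5,2,2-tetramethyl-1,3-dioxolane-4,5-dicarboxamide | CON(C)C(=O)[C@H]1OC(C)(C)O[C@@H]1C(=O)N(C)OC | intermediate
3 | (4S,5S)-5-acetyl-N-methoxy-N,2,2-trimethyl-1,3-dioxolane-4-carboxamide | CON(C)C(=O)[C@H]1OC(C)(C)O[C@@H]1C(C)=O | intermediate
4 | 4-(benzyloxy)but-2-yn-1-ol | OCC#CCOCc1ccccc1 | starting material
5 | cyclic vinylalanate: sodium 3-[(benzyloxy)methyl]-2,2-bis(2-methoxyethoxy)-2,5-dihydro-1,2-oxaalumol-2-uide | [Na+].COCCO[Al-]1(OCCOC)OCC=C1COCc1ccccc1 | intermediate (not isolated)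
6 | (Z)-4-(benzyloxy)-3-iodobut-2-en-1-ol | OC/C=C(\I)COCc1ccccc1 | intermediate
7 | (E)-4-(benzyloxy)-3-methylbut-2-en-1-ol | OC/C=C(\C)COCc1ccccc1 | intermediate
8 | (E)-[4-(benzyloxy)-3-methylbut-2-en-1-yl]boronic acid | OB(O)C/C=C(\C)COCc1ccccc1 | intermediate
9 | (4S,5S)-5-[(2R,3S)-3-[(benzyloxy)methyl]-2-hydroxy-3-methylpent-4-en-2-yl]-N-methoxy-N,2,2-trimethyl-1,3-dioxolane-4-carboxamide | CON(C)C(=O)[C@H]1OC(C)(C)O[C@@H]1[C@](C)(O)[C@](C)(COCc2ccccc2)C=C | intermediate
10 | hydroxy aldehyde: (4S,5S)-5-[(2R,3S)-3-[(benzyloxy)methyl]-2-hydroxy-3-methyl-4-oxobutan-2-yl]-N-methoxy-N,2,2-trimethyl-1,3-dioxolane-4-carboxamide | CON(C)C(=O)[C@H]1OC(C)(C)O[C@@H]1[C@](C)(O)[C@](C)(COCc2ccccc2)C=O | intermediate (not isolated)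
11 | (4S,5S)-5-[(2R,3S)-3-[(benzyloxy)methyl]-2,4-dihydroxy-3-methylbutan-2-yl]-N-methoxy-N,2,2-trimethyl-1,3-dioxolane-4-carboxamide | CON(C)C(=O)[C@H]1OC(C)(C)O[C@@H]1[C@](C)(O)[C@](C)(COCc2ccccc2)CO | intermediate
12 | (4S,5S)-5-[(2R,3R)-3-[(benzyloxy)methyl]-3-methyl-2,4-bis(triethylsilyloxy)butan-2-yl]-N-methoxy-N,2,2-trimethyl-1,3-dioxolane-4-carboxamide | CON(C)C(=O)[C@H]1OC(C)(C)O[C@@H]1[C@](C)(O[Si](CC)(CC)CC)[C@](C)(COCc2ccccc2)CO[Si](CC)(CC)CC | intermediate
13 | N-methoxy-N-methylpropanamide | CCC(=O)N(C)OC | starting material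
14 | β-keto Weinreb amide: N-methoxy-N,2-dimethyl-3-oxopropanamide bearing at C3 the (4S,5S)-dioxolanyl unit of 12 (C4 epimers; 6S,7S,8R,9R) | CON(C)C(=O)C(C)C(=O)[C@H]1OC(C)(C)O[C@@H]1[C@](C)(O[Si](CC)(CC)CC)[C@](C)(COCc2ccccc2)CO[Si](CC)(CC)CC | intermediate
15 | sodium (Z)-enolate of 14 (enolate oxygen on C5, cis to C3) | [Na+].CON(C)C(=O)/C(C)=C(\[O-])[C@H]1OC(C)(C)O[C@@H]1[C@](C)(O[Si](CC)(CC)CC)[C@](C)(COCc2ccccc2)CO[Si](CC)(CC)CC | intermediate (not isolated)
16 | (Z)-enol triflate of 14 (C5–OTf cis to C3; 6S,7S,8R,9R) | CON(C)C(=O)/C(C)=C(\OS(=O)(=O)C(F)(F)F)[C@H]1OC(C)(C)O[C@@H]1[C@](C)(O[Si](CC)(CC)CC)[C@](C)(COCc2ccccc2)CO[Si](CC)(CC)CC | intermediate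
17 | (E)-N-methoxy-N,2-dimethylbut-2-enamide bearing at C3 the dioxolanyl unit (tetrasubstituted C4=C5; 6R,7S,8R,9R) | CON(C)C(=O)/C(C)=C(\C)[C@H]1OC(C)(C)O[C@@H]1[C@](C)(O[Si](CC)(CC)CC)[C@](C)(COCc2ccccc2)CO[Si](CC)(CC)CC | intermediate
18 | (E)-2-methylbut-2-enal bearing at C3 the dioxolanyl unit (6R,7S,8R,9R) | O=C/C(C)=C(\C)[C@H]1OC(C)(C)O[C@@H]1[C@](C)(O[Si](CC)(CC)CC)[C@](C)(COCc2ccccc2)CO[Si](CC)(CC)CC | intermediate
19 | (E)-3-methylpenta-2,4-dien-2-yl dioxolane with O8 and O10 triethylsilyl ethers and O11 benzyl ether (6R,7S,8R,9R) | C=C/C(C)=C(\C)[C@H]1OC(C)(C)O[C@@H]1[C@](C)(O[Si](CC)(CC)CC)[C@](C)(COCc2ccccc2)CO[Si](CC)(CC)CC | intermediate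
20 | C10 aldehyde of the diene (O8 triethylsilyl, O11 benzyl; 6R,7S,8R,9S) | C=C/C(C)=C(\C)[C@H]1OC(C)(C)O[C@@H]1[C@](C)(O[Si](CC)(CC)CC)[C@](C)(COCc2ccccc2)C=O | intermediate
21 | diethyl (phenylsulfonyl)methylphosphonate | CCOP(=O)(CS(=O)(=O)c1ccccc1)OCC | starting material
22 | acyclic sulfonyl triene: (E)-diene, C6/C7 acetonide, O8 triethylsilyl, O11 benzyl, (E)-C10=C1 phenylsulfonyl alkene (6R,7S,8R,9S) | C=C/C(C)=C(\C)[C@H]1OC(C)(C)O[C@@H]1[C@](C)(O[Si](CC)(CC)CC)[C@](C)(COCc2ccccc2)/C=C/S(=O)(=O)c3ccccc3 | intermediate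
23 | C1-phenylsulfonyl trans-octalin, C6/C7 acetonide, O8 triethylsilyl, O11 benzyl (1R,5R,6R,7S,8R,9S,10S) | CC3(C)O[C@H]1[C@H](O3)[C@](C)(O[Si](CC)(CC)CC)[C@](C)(COCc5ccccc5)[C@H]2[C@H](S(=O)(=O)c4ccccc4)CC=C(C)[C@]12C | intermediate
24 | trans-octalin with C11 hydroxymethyl group, C6/C7 acetonide, O8 triethylsilyl (5R,6R,7S,8R,9S,10S) | CC3(C)O[C@H]1[C@H](O3)[C@](C)(O[Si](CC)(CC)CC)[C@](C)(CO)[C@H]2CCC=C(C)[C@]12C | intermediate
25 | C11 aldehyde (5R,6R,7S,8R,9R,10S) | CC3(C)O[C@H]1[C@H](O3)[C@](C)(O[Si](CC)(CC)CC)[C@](C)(C=O)[C@H]2CCC=C(C)[C@]12C | intermediate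
26 | (E)-C11=C12 alkenyl pinacol boronate (5R,6R,7S,8R,9R,10S) | CC3(C)O[C@H]1[C@H](O3)[C@](C)(O[Si](CC)(CC)CC)[C@](C)(/C=C/B4OC(C)(C)C(C)(C)O4)[C@H]2CCC=C(C)[C@]12C | intermediate
27 | 4-bromofuran-2(5H)-one | O=C1C=C(Br)CO1 | starting material
28 | (E)-dienyl butenolide, C6/C7 acetonide, O8 triethylsilyl (5R,6R,7S,8R,9R,10S) | CC3(C)O[C@H]1[C@H](O3)[C@](C)(O[Si](CC)(CC)CC)[C@](C)(/C=C/C4=CC(=O)OC4)[C@H]2CCC=C(C)[C@]12C | intermediate
29 | 6,7,8-triol (5R,6R,7S,8R,9R,10S) | O[C@H]1[C@H](O)[C@](C)(O)[C@](C)(/C=C/C2=CC(=O)OC2)[C@H]2CCC=C(C)[C@]12C | intermediate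
30 | CNP0383656.1, 6,7-diacetate (5R,6R,7S,8R,9R,10S) | CC(=O)O[C@H]1[C@H](OC(C)=O)[C@](C)(O)[C@](C)(/C=C/C2=CC(=O)OC2)[C@H]2CCC=C(C)[C@]12C | target

Total step count: 22 steps.
Longest linear sequence: 20 steps (steps 3–5 and 6–22, from 4); the tartrate line (steps 1, 2, 6–22) is 19 steps.

Steps most likely to fail

Step 16. The cycloaddition may be outrun by a [1,5]-hydrogen shift from the inside C19 methyl group or by thermal decay of the triene, or may leak through the tether-endo transition state to cis-fused material. Fallback (sets out from 20, returns at 24): a nitroalkene replaces the sulfone as traceless activator of the same C10=C1 dienophile. Henry reaction of 20 with nitromethane gives nitro alcohol F1, mesylation gives nitro mesylate F2, and elimination with triethylamine gives nitro triene F3. Its intramolecular Diels–Alder reaction is expected at 25–80 °C and should give nitro cycloadduct F4 with the same trans fusion. Radical denitration with Bu3SnH/AIBN gives benzyl ether F5, and debenzylation with Na in liquid NH3 gives 24.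

Step 6. Addition to the hindered ketone may be too slow, or the non-chelation facial preference may erode and deliver the C8 epimer. Fallback (sets out from 2, returns at 9): the order of the two carbon nucleophiles is reversed, so that the allyl unit meets an aldehyde and the methyl group a chelated ketone. Partial reduction of 2 with one equivalent of DIBAL-H gives amido aldehyde F6. Allylboration with 8 (Felkin–Anh, anti) gives secondary alcohol F7, and Dess–Martin oxidation gives ketone F8. MeMgBr in Et2O/CH2Cl2 at −78 °C then adds under O7 chelation, methyl anti to C6, before the Weinreb amide reacts, and gives 9.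

Step 19. The bulky lithiated diboronate may fail to add to the neopentyl aldehyde, or the elimination may lose its E preference. Fallback (sets out from 25, returns at 26): Seyferth–Gilbert homologation with the Ohira–Bestmann reagent (K2CO3, MeOH) gives alkyne F9, and Cp2Zr(H)Cl-catalysed syn-hydroboration with pinacolborane places boron on the terminal carbon and gives 26.

Further compounds

F1 | step 16 | nitro alcohol (C10 carbinol, C1 nitromethyl; C10 epimers) | C=C/C(C)=C(\C)[C@H]1OC(C)(C)O[C@@H]1[C@](C)(O[Si](CC)(CC)CC)[C@](C)(COCc2ccccc2)C(O)C[N+](=O)[O-]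
F2 | step 16 | nitro mesylate | C=C/C(C)=C(\C)[C@H]1OC(C)(C)O[C@@H]1[C@](C)(O[Si](CC)(CC)CC)[C@](C)(COCc2ccccc2)C(OS(C)(=O)=O)C[N+](=O)[O-]
F3 | step 16 | nitro triene ((E)-C10=C1 nitroalkene) | C=C/C(C)=C(\C)[C@H]1OC(C)(C)O[C@@H]1[C@](C)(O[Si](CC)(CC)CC)[C@](C)(COCc2ccccc2)/C=C/[N+](=O)[O-]
F4 | step 16 | nitro cycloadduct (C1-nitro trans-octalin) | CC3(C)O[C@H]1[C@H](O3)[C@](C)(O[Si](CC)(CC)CC)[C@](C)(COCc4ccccc4)[C@H]2[C@H]([N+](=O)[O-])CC=C(C)[C@]12C
F5 | step 16 | benzyl ether of 24 | CC3(C)O[C@H]1[C@H](O3)[C@](C)(O[Si](CC)(CC)CC)[C@](C)(COCc4ccccc4)[C@H]2CCC=C(C)[C@]12C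
F6 | step 6 | amido aldehyde: (4S,5S)-5-formyl-N-methoxy-N,2,2-trimethyl-1,3-dioxolane-4-carboxamide | CON(C)C(=O)[C@H]1OC(C)(C)O[C@@H]1C=O
F7 | step 6 | secondary alcohol (C8 carbinol, 8R; C9 as in 9) | CON(C)C(=O)[C@H]1OC(C)(C)O[C@@H]1[C@H](O)[C@](C)(COCc2ccccc2)C=C
F8 | step 6 | ketone (C8 carbonyl, quaternary C9) | CON(C)C(=O)[C@H]1OC(C)(C)O[C@@H]1C(=O)[C@](C)(COCc2ccccc2)C=C
F9 | step 19 | alkyne (C11≡C12 on C9) | CC3(C)O[C@H]1[C@H](O3)[C@](C)(O[Si](CC)(CC)CC)[C@](C)(C#C)[C@H]2CCC=C(C)[C@]12C
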